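A direct plan would diazotise 2-amino-3-bromophenol A1 to the ortho-quinone diazide 5-bromo-6-diazocyclohexa-2,4-dien-1-one A2, insert the rhodium carbene formed from A2 and Rh2(OAc)4 into one O–H bond of catechol A3 to give 3-bromo-2-(2-hydroxyphenoxy)phenol A4, and brominate A4 four times.
Its weakest steps would be:
- the diazotisation of A1 with isolation of A2, because a light- and heat-sensitive diazo compound would have to be extracted cold and used at once;
- the carbene O–H insertion that forms the diaryl ether A4, because it would lack precedent for a monocyclic halogenated quinone diazide with a free catechol, would compete with Wolff ring contraction and double insertion, and would consume a fivefold excess of A3.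

The route would rest on taking ring A (the 3,5-dibromo-2-hydroxyphenoxy ring) back to a cyclohexanone. Its C–OH would be the former carbonyl carbon, its ether carbon the former α-carbon, and its two bromines would sit ortho and para to that OH, exactly where a brominative aromatisation leaves them. The hindered ether bond could therefore be made by SN2 alkylation of a phenol that already holds ring B with its bromine next to the ether oxygen. One operation with bromine would then create benzene ring A, its phenol and two C–Br bonds. No diazo compound, no metal carbene and no excess coupling partner would be needed.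

Key step: step 2

Remark: 2, 3 and the transient 4 would be racemic; their stereocentres are erased when ring A becomes aromatic in step 2, and the target has none.

Step 1
Reactants: 1 2-bromo-6-methoxyphenol; 2 2-chlorocyclohexan-1-one
Product: 3 2-(2-bromo-6-methoxyphenoxy)cyclohexan-1-one (racemic)
Conditions: 2 (1.3 equiv), K2CO3 (1.5 equiv), KI (0.1 equiv), DMF, 50 °C, 16 h
Reagents that add atoms: none
Why: Williamson ether synthesis: the phenoxide of 1 should displace chloride (iodide after in situ exchange with KI) at the carbonyl-activated secondary carbon of 2 in an SN2 reaction, a di-ortho-substituted but weakly basic phenoxide being a known partner for secondary α-halo ketones and a poor trigger for Favorskii rearrangement; the new stereocentre forms as the racemate and is erased in step 2.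

Step 2
Reactants: 3 2-(2-bromo-6-methoxyphenoxy)cyclohexan-1-one
Product: 6 2,4-dibromo-6-(2-bromo-6-methoxyphenoxy)phenol, via 6-bromo-2-(2-bromo-6-methoxyphenoxy)cyclohex-2-en-1-one 4 (not isolated), via 2-(2-bromo-6-methoxyphenoxy)phenol 5 (not isolated)
Conditions: Br2 (2.0 equiv, dropwise), HBr/AcOH (cat.), AcOH, 20 °C, then 60 °C, N2 sweep; Br2 (2.05 equiv, dropwise), 20 °C; aq NaHSO3
Reagents that add atoms: bromine BrBr
Why: Acid-catalysed enolisation and α-bromination of 3 at C2 and C6 should be followed by loss of HBr from the α-bromo-α-aryloxy carbon to give bromo enone 4, whose dienol should lose the allylic bromide at C6 and a proton at C5 to give phenol 5, and 5 should then be substituted at once ortho and para to its new OH by the second portion of bromine. The closest known reaction type is the bromination–dehydrobromination aromatisation of cyclohexanones and cyclohexenones to bromophenols with Br2 in acetic acid. No ring is closed, the existing carbocycle is dehydrogenated to benzene ring A, and the stereocentre of 3 is erased while none is created. The substrate fixes the regiochemistry: the carbonyl carbon becomes C–OH, the α-carbon keeps the aryloxy group, and bromine is left only on the former α′ carbon (ortho) and on the para carbon, the two carbons meta to OH being neither α′ to the ketone nor activated by the phenol. Ring B has to stay untouched, which should follow from kinetics, since ketone bromination is zero order in bromine and phenol 5 reacts far faster than the bromoanisole ring, so that dropwise addition keeps free bromine low. The methyl ether of ring B prevents hemiketal formation and closure to a dibenzodioxin, and the two substituents ortho to its ether oxygen block acid-promoted cyclodehydration to a tetrahydrodibenzofuran.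

Step 3
Reactants: 6 2,4-dibromo-6-(2-bromo-6-methoxyphenoxy)phenol
Product: 7 3-bromo-2-(3,5-dibromo-2-hydroxyphenoxy)phenol
Conditions: BBr3 (3.0 equiv), CH2Cl2, −78 °C to rt; H2O, 0 °C
Reagents that add atoms: none
Why: Lewis acid demethylation of an aryl methyl ether: BBr3 should bind the methoxy oxygen and bromide should attack the methyl carbon in an SN2 reaction, whereas the diaryl ether oxygen (no sp3 carbon to attack) and the three C–Br bonds should stay intact; no stereocentre is involved.

Step 4
Reactants: 7 3-bromo-2-(3,5-dibromo-2-hydroxyphenoxy)phenol
Product: 8 3,4,6-tribromo-2-(3,5-dibromo-2-hydroxyphenoxy)phenol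
Conditions: Br2 (2.05 equiv), AcOH, 15 °C to rt, 2 h; aq NaHSO3; recrystallisation
Reagents that add atoms: bromine BrBr
Why: Electrophilic aromatic bromination under control of the free phenol of ring B: its open ortho carbon (C6) and para carbon (C4) are the only positions ortho or para to an OH in 7, because ring A has both of its such positions occupied and the three remaining C–H bonds are meta to OH on deactivated rings; no stereocentre is formed.

Compound list
1 | 2-bromo-6-methoxyphenol | COc1cccc(Br)c1O | starting material
2 | 2-chlorocyclohexan-1-one (racemic) | O=C1CCCCC1Cl | starting material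
3 | 2-(2-bromo-6-methoxyphenoxy)cyclohexan-1-one (racemic) | COc1cccc(Br)c1OC1CCCCC1=O | intermediate
4 | 6-bromo-2-(2-bromo-6-methoxyphenoxy)cyclohex-2-en-1-one (racemic) | COc1cccc(Br)c1OC1=CCCC(Br)C1=O | intermediate
5 | 2-(2-bromo-6-methoxyphenoxy)phenol | COc1cccc(Br)c1Oc1ccccc1O | intermediate
6 | 2,4-dibromo-6-(2-bromo-6-methoxyphenoxy)phenol | COc1cccc(Br)c1Oc1cc(Br)cc(Br)c1O | intermediate
7 | 3-bromo-2-(3,5-dibromo-2-hydroxyphenoxy)phenol | Oc1cccc(Br)c1Oc1cc(Br)cc(Br)c1O | intermediate
8 | 3,4,6-tribromo-2-(3,5-dibromo-2-hydroxyphenoxy)phenol | Oc1c(Br)cc(Br)cc1Oc1c(O)c(Br)cc(Br)c1Br | target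

Total step count: 4. Longest linear sequence: 4 steps.

Steps most likely to fail

First, step 2 (the key step). Bromine could add across the enol ether double bond of 4 and leave a sixth bromine ortho to the ether oxygen of ring A. HBr could cleave the α-aryloxy ketone before ring A is aromatic, and free bromine could begin to substitute ring B. The fallback would set out from 1 and come back at 6, giving up the de novo ring. Nucleophilic aromatic substitution of commercially available 2-fluorobenzaldehyde by 1 (K2CO3, DMAc, 120 °C) would give 2-(2-bromo-6-methoxyphenoxy)benzaldehyde F1. Baeyer–Villiger oxidation (mCPBA, CH2Cl2) would give 2-(2-bromo-6-methoxyphenoxy)phenyl formate F2, and hydrolysis (aq NaOH, MeOH, then acid) would give phenol 5, here isolated. Br2 (2.05 equiv) in AcOH would then give 6.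

Second, step 1. The di-ortho-substituted phenoxide could react slowly, so that elimination and self-condensation of 2 take over. The fallback would set out from 1 and come back at 3. Opening of cyclohexene oxide by the phenoxide of 1 (K2CO3, DMF, 110 °C) would give trans-2-(2-bromo-6-methoxyphenoxy)cyclohexan-1-ol F3 (racemic, trans by anti opening). Swern oxidation ((COCl)2, DMSO, Et3N, CH2Cl2, −78 °C) would then give 3.

Third, step 4. Bromination could run on to the carbons of ring A that lie ortho and para to the ether oxygen, attack a substituted carbon of ring A (ipso attack with dienone formation), or oxidise the electron-rich bis-phenol. The fallback would set out from 6 and come back at 8, with the phenol of ring A masked and deactivated as a sulfonate while ring B is brominated under control of its own free OH. Mesylation of 6 (MsCl, Et3N, CH2Cl2, 0 °C) would give 2,4-dibromo-6-(2-bromo-6-methoxyphenoxy)phenyl methanesulfonate F4. Demethylation (BBr3, CH2Cl2, −78 °C to rt) would give 2,4-dibromo-6-(2-bromo-6-hydroxyphenoxy)phenyl methanesulfonate F5, whose only free phenol is that of ring B. Br2 (2.05 equiv) in AcOH would give 2,4-dibromo-6-(2,3,5-tribromo-6-hydroxyphenoxy)phenyl methanesulfonate F6. Cleavage of the sulfonate (aq NaOH, MeOH, 60 °C, then HCl) would then give 8.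

Further compounds
F1 | step 2 | 2-(2-bromo-6-methoxyphenoxy)benzaldehyde | COc1cccc(Br)c1Oc1ccccc1C=O
F2 | step 2 | 2-(2-bromo-6-methoxyphenoxy)phenyl formate | COc1cccc(Br)c1Oc1ccccc1OC=O
F3 | step 1 | trans-2-(2-bromo-6-methoxyphenoxy)cyclohexan-1-ol (racemic, one enantiomer drawn) | COc1cccc(Br)c1O[C@@H]1CCCC[C@H]1O
F4 | step 4 | 2,4-dibromo-6-(2-bromo-6-methoxyphenoxy)phenyl methanesulfonate | COc1cccc(Br)c1Oc1cc(Br)cc(Br)c1OS(C)(=O)=O
F5 | step 4 | 2,4-dibromo-6-(2-bromo-6-hydroxyphenoxy)phenyl methanesulfonate | Oc1cccc(Br)c1Oc1cc(Br)cc(Br)c1OS(C)(=O)=O
F6 | step 4 | 2,4-dibromo-6-(2,3,5-tribromo-6-hydroxyphenoxy)phenyl methanesulfonate | Oc1c(Br)cc(Br)c(Br)c1Oc1cc(Br)cc(Br)c1OS(C)(=O)=O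
A1 | direct plan | 2-amino-3-bromophenol | Nc1c(O)cccc1Br
A2 | direct plan | 5-bromo-6-diazocyclohexa-2,4-dien-1-one | O=C1C=CC=C(Br)C1=[N+]=[N-]
A3 | direct plan | catechol (benzene-1,2-diol) | Oc1ccccc1O
A4 | direct plan | 3-bromo-2-(2-hydroxyphenoxy)phenol | Oc1ccccc1Oc1c(O)cccc1Br
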